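**Retrosynthetic overview**
1. Target ⇒ C8–O ester bond: macrocyclic 8‑alcohol plus O‑silylated 2‑(hydroxymethyl)acrylic acid.
2. Ten‑membered carbocycle (last ring) ⇒ C7–C8. C7 is the β‑carbon of the butenolide and C8 is an aldehyde carbon, so both are natural electrophiles. C7 is used as a β‑acylvinyl anion (d3), made from C7–Br with CrCl2/NiCl2.
3. C8–C9–C10(CH3) ⇒ anti‑crotylboration of the C1 aldehyde, hydroboration, double oxidation.
4. Butenolide (second ring) ⇒ C6–C7. The same carbon is used first as a bromoalkenylmagnesium reagent from ethyl 2‑(acetoxymethyl)‑3,3‑dibromoacrylate. It adds to the epoxy aldehyde and the adduct lactonises.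
5. Oxirane (first ring) ⇒ Sharpless epoxidation of nerol, which supplies C1–C6, the C4 methyl and the Z geometry needed for the cis‑epoxide.

Assumption: germacrane numbering is used (C1 ketone, C4/C5 oxirane, C6 lactone carbinol, C7=C11 butenolide alkene, C8 ester carbinol, C10 methyl‑bearing carbon, C12 lactone C=O, C13 CH2OAc). The SMILES reads (4R,5S,6S,8S,10R) with C3 and C6 cis on the oxirane.

Step 1
Reactants: 1 nerol
Product: 2 (2S,3R)-2,3-epoxynerol
Conditions: Ti(OiPr)4 (10 mol%), L-(+)-diethyl tartrate (12 mol%), t-BuOOH, 4 Å MS, CH2Cl2, −20 °C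
Reagents that add atoms: tert-butyl hydroperoxide, CC(C)(C)OO
Why: Sharpless asymmetric epoxidation: the catalyst formed from Ti(OiPr)4 and the L-tartrate oxidises only the allylic alkene, from the face that gives the (2S,3R)-epoxide (about 90–94% ee), which sets C4 (R) and C5 (S), and the retained Z geometry puts C3 and C6 cis.

Step 2
Reactants: 2 (2S,3R)-2,3-epoxynerol
Product: 3 (2R,3R)-3-methyl-3-(4-methylpent-3-en-1-yl)oxirane-2-carbaldehyde
Conditions: TEMPO (10 mol%), PhI(OAc)2, CH2Cl2, rt
Reagents that add atoms: none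
Why: The TEMPO/oxoammonium oxidation stops at the aldehyde under near-neutral conditions, spares the epoxide and alkene, and touches no stereocentre (the C5 label changes only because CHO outranks C4).

Step 3
Reactants: 4 ethyl bromopyruvate
Product: 5 ethyl 3-acetoxy-2-oxopropanoate
Conditions: KOAc, acetone, 0 °C to rt
Reagents that add atoms: potassium acetate, CC(=O)[O-].[K+]
Why: SN2 displacement at an α-halo ketone is fast, and the weakly basic carboxylate avoids self-condensation of the pyruvate.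

Step 4
Reactants: 5 ethyl 3-acetoxy-2-oxopropanoate
Product: 6 ethyl 2-(acetoxymethyl)-3,3-dibromoprop-2-enoate
Conditions: CBr4 (2 equiv), PPh3 (4 equiv), CH2Cl2, 0 °C
Reagents that add atoms: carbon tetrabromide, BrC(Br)(Br)Br
Why: Ramirez dibromoolefination (first stage of the Corey–Fuchs sequence): Ph3P=CBr2 formed in situ undergoes a Wittig reaction at the very electrophilic keto group and leaves both esters alone.

Step 5
Reactants: 6 ethyl 2-(acetoxymethyl)-3,3-dibromoprop-2-enoate; 3 (2R,3R)-3-methyl-3-(4-methylpent-3-en-1-yl)oxirane-2-carbaldehyde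
Product: 9 {(5R)-4-bromo-5-[(2S,3R)-3-methyl-3-(4-methylpent-3-en-1-yl)oxiran-2-yl]-2-oxo-2,5-dihydrofuran-3-yl}methyl acetate, via bromoalkenylmagnesium chloride 7 (not isolated), via chloromagnesium alkoxide 8 (not isolated)
Conditions: 6 (1.2 equiv), i-PrMgCl (1.05 equiv per 6), THF, −78 °C, 20 min; add 3, −78 to 0 °C; water quench
Reagents that add atoms: none
Why: Ester-chelated bromine–magnesium exchange places Mg cis to CO2Et, so C7 becomes a β-acylvinyl anion (d3 synthon) that adds to the cis-substituted epoxy aldehyde in the Felkin–Anh (anti) sense to set C6, and the alkoxide lactonises onto the cis ester while the second bromine stays on C7 (C6 has the target's 6S arrangement and is labelled R here only because Br raises C7).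

Step 6
Reactants: 9 bromobutenolide with prenyl tail
Product: 11 {(5R)-4-bromo-5-[(2S,3R)-3-methyl-3-(3-oxopropyl)oxiran-2-yl]-2-oxo-2,5-dihydrofuran-3-yl}methyl acetate, via secondary ozonide 10 (not isolated)
Conditions: O3, CH2Cl2, −78 °C; Me2S, −78 °C to rt
Reagents that add atoms: ozone, [O-][O+]=O
Why: Ozonolysis with reductive work-up takes the electron-rich trisubstituted alkene, while the electron-poor tetrasubstituted bromobutenolide alkene is inert, and no stereocentre is involved.

Step 7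
Reactants: 11 bromobutenolide C1 aldehyde; 12 (E)-crotylboronic acid pinacol ester
Product: 14 {(5R)-4-bromo-5-[(2S,3R)-3-[(3S,4R)-3-hydroxy-4-methylhex-5-en-1-yl]-3-methyloxiran-2-yl]-2-oxo-2,5-dihydrofuran-3-yl}methyl acetate, via pinacol borate ester 13 (not isolated)
Conditions: 12 (1.3 equiv), (R)-TRIP phosphoric acid (5 mol%), 4 Å MS, toluene, −30 °C; neutral aqueous work-up, Et3N-buffered silica
Reagents that add atoms: none
Why: Chiral phosphoric acid-catalysed crotylboration runs through a closed Zimmerman–Traxler chair, so the E-crotyl geometry gives the anti pair and the (R)-catalyst directs attack to the Re face of the aldehyde, which sets C10 as R (the C1 carbinol, S, is erased in step 9, and the O–B bond masks the hydroxyl from the epoxide during the reaction).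

Step 8
Reactants: 14 anti homoallylic alcohol
Product: 16 {(5R)-4-bromo-5-[(2S,3R)-3-[(3S,4R)-3,6-dihydroxy-4-methylhexyl]-3-methyloxiran-2-yl]-2-oxo-2,5-dihydrofuran-3-yl}methyl acetate, via bis(9-BBN) adduct 15 (not isolated)
Conditions: 9-BBN-H (2.5 equiv), THF, 0 °C to rt; 30% H2O2, pH 7 phosphate buffer, 0 °C to rt
Reagents that add atoms: hydrogen peroxide, OO
Why: Hydroboration–oxidation: 9-BBN-H (one equivalent is consumed by the OH) adds anti-Markovnikov to the only unhindered electron-rich alkene, and buffered peroxide replaces boron by OH without exposing the bromobutenolide, acetate or epoxide to strong base.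

Step 9
Reactants: 16 1,4-diol
Product: 18 {(5R)-4-bromo-5-[(2S,3R)-3-methyl-3-[(4R)-4-methyl-3,6-dioxohexyl]oxiran-2-yl]-2-oxo-2,5-dihydrofuran-3-yl}methyl acetate, via bis(alkoxysulfonium) dichloride 17 (not isolated)
Conditions: (COCl)2, DMSO, CH2Cl2, −78 °C; Et3N, −78 to −20 °C
Reagents that add atoms: none
Why: Swern oxidation activates both hydroxyls as alkoxysulfonium ions before base is added, so the 1,4-diol gives the keto aldehyde instead of a lactol or lactone, and the short cold contact with amine leaves C10 and C6 intact.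

Step 10
Reactants: 18 bromobutenolide keto aldehyde
Product: 21 (4R,5S,6S,8S,10R)-13-acetoxy-4,5-epoxy-8-hydroxy-1-oxogermacr-7(11)-en-12,6-olide, via alkenylchromium dichloride 19 (not isolated), via dichlorochromium alkoxide 20 (not isolated)
Conditions: CrCl2 (10 equiv), NiCl2 (0.1 equiv), degassed DMSO, 2 mM, 18 added over 12 h, rt; aqueous work-up
Reagents that add atoms: none
Why: Nozaki–Hiyama–Kishi macrocyclisation: zerovalent nickel inserts into the activated C7–Br bond and transmetallation gives a trivalent alkenylchromium species, so the normally electrophilic β-carbon C7 acts as a β-acylvinyl anion that adds only to the aldehyde (ketone, esters and epoxide are tolerated); the cis-epoxide turn holds the chain ends close, and C5 with the chromium-binding epoxide oxygen blocks one face of the flat butenolide, so C8 should bond from the H-6 face with C9 turned into the ring, which is Re-face attack and gives 8S.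

Step 11
Reactants: 22 ethyl 2-(hydroxymethyl)acrylate
Product: 23 ethyl 2-{[(tert-butyldimethylsilyl)oxy]methyl}acrylate
Conditions: TBSCl, imidazole, CH2Cl2, rt
Reagents that add atoms: tert-butyldimethylsilyl chloride, CC(C)(C)[Si](C)(C)Cl
Why: Standard silyl protection of a primary allylic alcohol prevents self-esterification of the side-chain acid later.

Step 12
Reactants: 23 ethyl 2-{[(tert-butyldimethylsilyl)oxy]methyl}acrylate
Product: 24 2-{[(tert-butyldimethylsilyl)oxy]methyl}acrylic acid
Conditions: LiOH, THF–H2O, 0 °C to rt; 1 M HCl to pH 4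
Reagents that add atoms: lithium hydroxide, [Li+].[OH-]
Why: Saponification of the unhindered ethyl ester is faster than conjugate addition to the α-substituted acrylate, and the TBS ether survives.

Step 13
Reactants: 24 2-{[(tert-butyldimethylsilyl)oxy]methyl}acrylic acid; 21 macrocyclic 8-alcohol
Product: 26 8-O-(2-{[(tert-butyldimethylsilyl)oxy]methyl}acryloyl) derivative of 21, via mixed anhydride 25 (not isolated)
Conditions: 24, 2,4,6-trichlorobenzoyl chloride, Et3N, toluene, rt; then 21, DMAP, rt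
Reagents that add atoms: none
Why: Yamaguchi esterification: DMAP attacks the less hindered acryloyl carbonyl of the mixed anhydride and acylates the hindered allylic alcohol, and the C8–O bond is not broken so 8S is retained.

Step 14
Reactants: 26 silyl-protected target
Product: 27 target CNP0258719.1
Conditions: HF·pyridine, pyridine, THF, 0 °C
Reagents that add atoms: none
Why: Fluoride-driven desilylation under pyridine buffering frees the primary alcohol without base (no loss of acetate or epoxide opening through C6 deprotonation) and without acid strong enough to open the oxirane.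

**Compound list**
1 | nerol, (2Z)-3,7-dimethylocta-2,6-dien-1-ol | CC(C)=CCC/C(C)=C\CO | starting material
2 | [(2S,3R)-3-methyl-3-(4-methylpent-3-en-1-yl)oxiran-2-yl]methanol | CC(C)=CCC[C@@]1(C)O[C@H]1CO | intermediate
3 | (2R,3R)-3-methyl-3-(4-methylpent-3-en-1-yl)oxirane-2-carbaldehyde | CC(C)=CCC[C@@]1(C)O[C@H]1C=O | intermediate
4 | ethyl 3-bromo-2-oxopropanoate | CCOC(=O)C(=O)CBr | starting material
5 | ethyl 3-acetoxy-2-oxopropanoate | CCOC(=O)C(=O)COC(C)=O | intermediate
6 | ethyl 2-(acetoxymethyl)-3,3-dibromoprop-2-enoate | CCOC(=O)C(COC(C)=O)=C(Br)Br | intermediate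
7 | ethyl (E)-2-(acetoxymethyl)-3-bromo-3-(chloromagnesio)prop-2-enoate, Mg cis to CO2Et | CCOC(=O)/C(COC(C)=O)=C(Br)\[Mg]Cl | intermediate
8 | chloromagnesium alkoxide of the adduct of 7 and 3, carbinol carbon cis to CO2Et | CCOC(=O)/C(COC(C)=O)=C(Br)\[C@H](O[Mg]Cl)[C@@H]1O[C@]1(C)CCC=C(C)C | intermediate
9 | {(5R)-4-bromo-5-[(2S,3R)-3-methyl-3-(4-methylpent-3-en-1-yl)oxiran-2-yl]-2-oxo-2,5-dihydrofuran-3-yl}methyl acetate | CC(C)=CCC[C@@]1(C)O[C@H]1[C@H]1OC(=O)C(COC(C)=O)=C1Br | intermediate
10 | secondary ozonide (3,3-dimethyl-1,2,4-trioxolan-5-yl compound) of 9, ozonide CH centre undefined | CC1(C)OOC(CC[C@@]2(C)O[C@H]2[C@H]2OC(=O)C(COC(C)=O)=C2Br)O1 | intermediate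
11 | {(5R)-4-bromo-5-[(2S,3R)-3-methyl-3-(3-oxopropyl)oxiran-2-yl]-2-oxo-2,5-dihydrofuran-3-yl}methyl acetate | O=CCC[C@@]1(C)O[C@H]1[C@H]1OC(=O)C(COC(C)=O)=C1Br | intermediate
12 | (E)-crotylboronic acid pinacol ester | C/C=C/CB1OC(C)(C)C(C)(C)O1 | starting material
13 | O-(pinacolatoboryl) derivative of 14 | C=C[C@@H](C)[C@@H](OB1OC(C)(C)C(C)(C)O1)CC[C@@]1(C)O[C@H]1[C@H]1OC(=O)C(COC(C)=O)=C1Br | intermediate
14 | {(5R)-4-bromo-5-[(2S,3R)-3-[(3S,4R)-3-hydroxy-4-methylhex-5-en-1-yl]-3-methyloxiran-2-yl]-2-oxo-2,5-dihydrofuran-3-yl}methyl acetate | C=C[C@@H](C)[C@@H](O)CC[C@@]1(C)O[C@H]1[C@H]1OC(=O)C(COC(C)=O)=C1Br | intermediate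
15 | C8-(9-BBN) alkylborane and C1-O-(9-BBN) borinate of 14 | B1(C2CCCC1CCC2)CC[C@@H](C)[C@@H](OB1C2CCCC1CCC2)CC[C@@]1(C)O[C@H]1[C@H]1OC(=O)C(COC(C)=O)=C1Br | intermediate
16 | {(5R)-4-bromo-5-[(2S,3R)-3-[(3S,4R)-3,6-dihydroxy-4-methylhexyl]-3-methyloxiran-2-yl]-2-oxo-2,5-dihydrofuran-3-yl}methyl acetate | OCC[C@@H](C)[C@@H](O)CC[C@@]1(C)O[C@H]1[C@H]1OC(=O)C(COC(C)=O)=C1Br | intermediate
17 | bis(dimethylalkoxysulfonium) dichloride of 16 | C[S+](C)OCC[C@@H](C)[C@@H](O[S+](C)C)CC[C@@]1(C)O[C@H]1[C@H]1OC(=O)C(COC(C)=O)=C1Br.[Cl-].[Cl-] | intermediate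
18 | {(5R)-4-bromo-5-[(2S,3R)-3-methyl-3-[(4R)-4-methyl-3,6-dioxohexyl]oxiran-2-yl]-2-oxo-2,5-dihydrofuran-3-yl}methyl acetate | O=CC[C@@H](C)C(=O)CC[C@@]1(C)O[C@H]1[C@H]1OC(=O)C(COC(C)=O)=C1Br | intermediate
19 | C7-(dichlorochromio) analogue of 18 | O=CC[C@@H](C)C(=O)CC[C@@]1(C)O[C@H]1[C@H]1OC(=O)C(COC(C)=O)=C1[Cr](Cl)Cl | intermediate
20 | 8-O-(dichlorochromio) alkoxide of 21 | Cl[Cr](Cl)O[C@H]1C[C@@H](C)C(=O)CC[C@@]2(C)O[C@H]2[C@H]2OC(=O)C(COC(C)=O)=C12 | intermediate
21 | (4R,5S,6S,8S,10R)-13-acetoxy-4,5-epoxy-8-hydroxy-1-oxogermacr-7(11)-en-12,6-olide | O[C@H]1C[C@@H](C)C(=O)CC[C@@]2(C)O[C@H]2[C@H]2OC(=O)C(COC(C)=O)=C12 | intermediate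
22 | ethyl 2-(hydroxymethyl)acrylate | C=C(CO)C(=O)OCC | starting material
23 | ethyl 2-{[(tert-butyldimethylsilyl)oxy]methyl}acrylate | C=C(CO[Si](C)(C)C(C)(C)C)C(=O)OCC | intermediate
24 | 2-{[(tert-butyldimethylsilyl)oxy]methyl}acrylic acid | C=C(CO[Si](C)(C)C(C)(C)C)C(=O)O | intermediate
25 | mixed anhydride of 24 and 2,4,6-trichlorobenzoic acid | C=C(CO[Si](C)(C)C(C)(C)C)C(=O)OC(=O)c1c(Cl)cc(Cl)cc1Cl | intermediate
26 | (4R,5S,6S,8S,10R)-13-acetoxy-4,5-epoxy-1-oxo-8-(2-{[(tert-butyldimethylsilyl)oxy]methyl}acryloyloxy)germacr-7(11)-en-12,6-olide | C=C(CO[Si](C)(C)C(C)(C)C)C(=O)O[C@H]1C[C@@H](C)C(=O)CC[C@@]2(C)O[C@H]2[C@H]2OC(=O)C(COC(C)=O)=C12 | intermediate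
27 | (4R,5S,6S,8S,10R)-13-acetoxy-4,5-epoxy-8-[2-(hydroxymethyl)acryloyloxy]-1-oxogermacr-7(11)-en-12,6-olide | C=C(CO)C(=O)O[C@H]1C[C@@H](C)C(=O)CC[C@@]2(C)O[C@H]2[C@H]2OC(=O)C(COC(C)=O)=C12 | target

**Totals:** 14 steps in all. The longest linear sequence is 10 steps from nerol (steps 1, 2, 5, 6, 7, 8, 9, 10, 13, 14).

**Steps most likely to fail**

Step 10 carries the highest risk. A strained ten-membered ring has to close, the nucleophile is an electron-poor alkenylchromium species that can be protonated instead, and the facial argument for 8S is only a model and could give 8R. The fallback sets out from 18 and reverses the polarity at C8 instead of C7. Aldehyde C–H abstraction gives the acyl radical, which nickel couples with the C7–Br bond (Ir[dF(CF3)ppy]2(dtbbpy)PF6, NiBr2(dtbbpy), quinuclidine, K2CO3, dioxane, blue light, high dilution). This gives (4R,5S,6S,10R)-13-acetoxy-4,5-epoxy-1,8-dioxogermacr-7(11)-en-12,6-olide F1. Reduction of the conjugated C8 carbonyl with (R)-Me-CBS and catecholborane at −78 °C then sets 8S under reagent control. Hydride should also prefer the outer face of the ring. The route is rejoined at 21.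

Step 5 is second. The acetate may compete for the Grignard reagent or for chelation during the exchange, the carbenoid may decompose before it adds, and the Felkin–Anh ratio may be modest. The fallback sets out from 23 and 3 and carries C13 as a silyl ether until the C6–C7 bond is in place.
- Ozonolysis of 23 (O3, then Me2S) gives ethyl 3-[(tert-butyldimethylsilyl)oxy]-2-oxopropanoate F2.
- CBr4/PPh3 converts F2 into ethyl 3,3-dibromo-2-{[(tert-butyldimethylsilyl)oxy]methyl}prop-2-enoate F3.
- i-PrMgCl followed by 3 gives the silyl ether bromobutenolide F4.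
- HF·pyridine frees the hydroxymethyl bromobutenolide F5, and Ac2O/pyridine returns to the route at 9.

Step 13 is third. The C8 hydroxyl is hindered, can hide as a hemiketal with the C1 ketone, and sits in a base-sensitive molecule. The fallback sets out from 21 and builds the side chain on the macrocycle instead of bringing it in. The small acryloyl chloride (Et3N, CH2Cl2, −20 °C) gives the 8-O-acryloyl ester F6. A Morita–Baylis–Hillman reaction with aqueous formaldehyde and DABCO in dioxane–water then installs the hydroxymethyl group. This rejoins the route directly at 27 without any silyl group.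

**Further compounds**
F1 | step 10 | (4R,5S,6S,10R)-13-acetoxy-4,5-epoxy-1,8-dioxogermacr-7(11)-en-12,6-olide | O=C1C[C@@H](C)C(=O)CC[C@@]2(C)O[C@H]2[C@H]2OC(=O)C(COC(C)=O)=C12
F2 | step 5 | ethyl 3-[(tert-butyldimethylsilyl)oxy]-2-oxopropanoate | CCOC(=O)C(=O)CO[Si](C)(C)C(C)(C)C
F3 | step 5 | ethyl 3,3-dibromo-2-{[(tert-butyldimethylsilyl)oxy]methyl}prop-2-enoate | CCOC(=O)C(CO[Si](C)(C)C(C)(C)C)=C(Br)Br
F4 | step 5 | (5R)-4-bromo-3-{[(tert-butyldimethylsilyl)oxy]methyl}-5-[(2S,3R)-3-methyl-3-(4-methylpent-3-en-1-yl)oxiran-2-yl]furan-2(5H)-one | CC(C)=CCC[C@@]1(C)O[C@H]1[C@H]1OC(=O)C(CO[Si](C)(C)C(C)(C)C)=C1Br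
F5 | step 5 | (5R)-4-bromo-3-(hydroxymethyl)-5-[(2S,3R)-3-methyl-3-(4-methylpent-3-en-1-yl)oxiran-2-yl]furan-2(5H)-one | CC(C)=CCC[C@@]1(C)O[C@H]1[C@H]1OC(=O)C(CO)=C1Br
F6 | step 13 | (4R,5S,6S,8S,10R)-13-acetoxy-8-acryloyloxy-4,5-epoxy-1-oxogermacr-7(11)-en-12,6-olide | C=CC(=O)O[C@H]1C[C@@H](C)C(=O)CC[C@@]2(C)O[C@H]2[C@H]2OC(=O)C(COC(C)=O)=C12
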